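## Analysis of the target

Target 15 is 4-[(2S)-2,3-dihydroxy-3-methylbutyl]-3-[(1E,3S,4S,5E)-3,4-dihydroxyundeca-1,5-dien-1-yl]-2-(hydroxymethyl)phenol (C23H36O6). It has one benzene ring (ring A) and two open chains. Ring A is 1,2,3,4-tetrasubstituted: C1–OH, C2–CH2OH, C3–C1'H=C2'H (E) and C4–C1''H2, with hydrogen only at C5 and C6. C3 is flanked on both sides and is the most crowded carbon.

C3' and C4' are both S and form a threo (syn) diol between the two E alkenes C1'=C2' and C5'=C6', so the segment C1'–C6' is locally C2-symmetric. C2'' (S) is a secondary carbinol next to the tertiary carbinol C3''. Ring A separates it from C3', so no relay between the two sets of stereocentres is possible.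

The sensitive groups are:
- the salicyl alcohol (C1–OH with C2–CH2OH), which can form an o-quinone methide;
- the cinnamyl-type allylic C3'–OH, which can ionise, with the C2''–OH placed to close a six-membered ether onto C1';
- the two 1,2-diols and the phenol.

The plan is built on the triad C2/C3/C4 of ring A. C3 bears an E-vinyl carbon. Its neighbour C4 bears a CH2 whose next atom (C2'') is a carbinol. Its other neighbour C2 is already substituted. This is the imprint of an ipso-Heck/ortho-alkylation of an ortho-substituted aryl iodide with a terminal epoxide.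

The difficulty is threefold: making two C–C bonds at adjacent crowded ring carbons without a chain of halogenations and couplings, bringing in three stereocentres as single isomers, and freeing six hydroxyl groups at the end without ionising C3'.

## Retrosynthetic reasoning

**15 to 14.** Only protecting groups are removed. The two ketals (C1–O/C2–CH2O and C3'–O/C4'–O) and the silyl ether at C3''–O are all labile to dilute aqueous acid, so one operation frees everything and no carbon–carbon bond is touched.

**14 to 12 and 13.** The C5'=C6' alkene is cut by cross metathesis. This is the only cut in the chain that leaves a terminal vinyl group on C4'. With it, the chain part of 12 can be traced to a C2-symmetric divinyl unit. The forward reaction must be E-selective and must leave the hindered styrene C1'=C2' alone.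

**12 to 5, 8 and 11 (key disconnection).** The bonds C3–C1' and C4–C1'' are cut together.
- Iodide 5 carries the iodine at the future C3, a free C–H at the future C4 and the CH2O group at the future C2.
- Epoxide 8 is the whole C1''–C4'' chain with C2'' already set.
- Diene 11 is C1'–C6' with C3' and C4' already set.

The forward reaction is a palladium-catalysed three-component union mediated by a strained bicyclic alkene. It alkylates the ortho C–H with the CH2 end of 8 and then vinylates the ipso carbon with 11. One operation turns a trisubstituted ring into the tetrasubstituted one, joins three fragments and brings all three stereocentres into one molecule. The two vinyl groups of 11 are homotopic, so the coupling cannot choose the wrong end.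

**5 to 1.** Iodide 5 comes from bromide 3 by halogen–lithium exchange (through 4) and iodination. Bromide 3 comes from diol 2 by ketalisation, and 2 from commercial aldehyde 1 by hydride reduction. The 1,2,3-pattern is bought, not made.

**8 to 6.** The silyl ether 8 comes from alcohol 7. Alcohol 7 comes from commercial methyl (S)-glycidate 6 by double addition of a methyl nucleophile to the ester. C2'' is bought, and none of its bonds is broken on the way to 15.

**11 to 9.** The two vinyl groups come from the two ester groups of the commercial L-tartrate-derived diester 9. This takes a half-reduction to dialdehyde 10 and a double Wittig methylenation in one flask. C3' and C4' are bought as a pair.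

## Alternatives that were turned down

**Alternative 1:** (the textbook route) C3–C1' and C4–C1'' are cut one after the other and C2'' is set last.
- Forward: a plain Heck coupling of 5 with 11 gives styrene A1. Bromination para to the ring oxygen gives bromide A2. Stille or Negishi prenylation gives prenylarene A3. Sharpless asymmetric dihydroxylation of A3 with AD-mix-α (K2OsO2(OH)4, (DHQ)2PHAL, K3Fe(CN)6) follows, then tail attachment and deprotection.
- Turned down: each ring bond needs its own activation and its own coupling, which adds three to four linear steps. The electrophilic bromination must spare a styrene and a vinyl group. The second coupling takes place next to the styrene. The osmylation must pick one alkene out of three, and it sets C2'' late, by reagent control, on the most advanced material.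

**Alternative 2:** an aryne across C2 and C3 of ring A takes up the chain at C3 and a one-carbon electrophile at C2.
- Forward: fluoride generates the aryne from silyl triflate A4. An alkenylcopper reagent made from vinyl iodide A5 adds to it, and DMF traps the aryl metal to give aldehyde A6.
- The regiochemistry would be right. The C1 alkoxy group distorts the triple bond so that the nucleophile attacks C3, and the charge builds up at C2 beside the withdrawing oxygen.
- Turned down: A4 is itself a 1,2,3,4-tetrasubstituted benzene that already carries the C4 side chain, so the ring problem is moved and not solved. The attack at C3 takes place beside that side chain. The most valuable fragment would have to be used in excess against a short-lived aryne.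

**Alternative 3:** all three stereocentres are set by one catalyst, cutting the four C–O bonds at C2'', C3'', C3' and C4'.
- Forward: a double Sharpless dihydroxylation of tetraene A7 with AD-mix-α. The mnemonic predicts S at C2'' and S,S at C3'/C4' from the same ligand.
- Turned down: in an aryl-conjugated triene, osmylation prefers the terminal, alkyl-substituted and most electron-rich C5'=C6' bond, which leaves the longer aryl-diene chromophore intact. Attack at the central C3'=C4' bond breaks conjugation on both sides. The wrong regioisomer and over-oxidation are therefore expected, and A7 still needs the stepwise ring construction of alternative 1.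

Key step: step 7

Assumption: 1, 6 (S enantiomer), 9 (4R,5R, from L-tartaric acid) and 13 are taken as commercial. The locants C1–C6, C1'–C11' and C1''–C4'' are those of the name of 15 given above.

## Steps

Step 1
Reactants: 1 2-bromo-6-hydroxybenzaldehyde
Product: 2 3-bromo-2-(hydroxymethyl)phenol
Conditions: NaBH4 (1.0 equiv), MeOH, 0 °C
Reagents that add atoms: none
Why: Borohydride reduction of an aromatic aldehyde; the aryl bromide and the phenol are inert and no stereocentre is involved.

Step 2
Reactants: 2 3-bromo-2-(hydroxymethyl)phenol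
Product: 3 5-bromo-2,2-dimethyl-4H-benzo[d][1,3]dioxine
Conditions: 2,2-dimethoxypropane (3 equiv), p-TsOH·H2O (2 mol %), acetone, rt
Reagents that add atoms: 2,2-dimethoxypropane, COC(C)(C)OC
Why: Acid-catalysed transketalisation closes the six-membered ketal over the phenol and the benzylic alcohol, the standard protection of salicyl alcohols. One group masks both oxygens, resists base and organometallics, and keeps the ortho substituent small.

Step 3
Reactants: 3 5-bromo-2,2-dimethyl-4H-benzo[d][1,3]dioxine
Product: 5 5-iodo-2,2-dimethyl-4H-benzo[d][1,3]dioxine, via aryllithium 4 (not isolated)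
Conditions: n-BuLi (1.05 equiv), THF, −78 °C; then I2 (1.1 equiv), THF, −78 °C to rt
Reagents that add atoms: iodine, [I][I]
Why: Bromine–lithium exchange followed by iodinolysis; the ketal has no acidic or electrophilic site at −78 °C. The iodide is needed because the key step starts with oxidative addition under mild conditions.

Step 4
Reactants: 6 methyl (2S)-oxirane-2-carboxylate
Product: 7 2-[(2S)-oxiran-2-yl]propan-2-ol
Conditions: MeMgCl (2.2 equiv), THF, −78 to −30 °C; aq NH4Cl
Reagents that add atoms: methylmagnesium chloride, C[Mg]Cl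
Why: Double Grignard addition to the ester, which at low temperature reacts far faster than the epoxide; chloride as counter-ion limits halohydrin formation. No bond at the stereocentre is broken, and the descriptor stays S because C(CH3)2OH, like CO2CH3, outranks the ring CH2.

Step 5
Reactants: 7 2-[(2S)-oxiran-2-yl]propan-2-ol
Product: 8 triethyl({2-[(2S)-oxiran-2-yl]propan-2-yl}oxy)silane
Conditions: Et3SiCl (1.3 equiv), imidazole (2.5 equiv), DMAP (10 mol %), DMF, rt
Reagents that add atoms: chlorotriethylsilane, CC[Si](Cl)(CC)CC
Why: Imidazole-promoted silylation without a Lewis acid, so the epoxide is neither opened nor rearranged. The silyl ether blocks Payne migration and chelation in the key step, makes the small epoxide easy to handle, and falls off in the final acid step.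

Step 6
Reactants: 9 dimethyl (4R,5R)-2,2-dimethyl-1,3-dioxolane-4,5-dicarboxylate
Product: 11 (4S,5S)-4,5-diethenyl-2,2-dimethyl-1,3-dioxolane, via dialdehyde 10 (not isolated)
Conditions: i-Bu2AlH (2.1 equiv), toluene, −78 °C; then Ph3P=CH2 [Ph3PCH3Br (3.0 equiv), KN(SiMe3)2 (2.9 equiv), THF], −78 °C to rt
Reagents that add atoms: methyltriphenylphosphonium bromide, [Br-].C[P+](c1ccccc1)(c1ccccc1)c1ccccc1
Why: One-flask half-reduction and double Wittig methylenation; the aluminium hemiacetals release the aldehyde only as the ylide consumes it, so the sensitive dialdehyde is never handled. The trans-dioxolane is the favoured diastereomer, which guards against α-epimerisation, and the descriptors change from R,R to S,S only because vinyl ranks below the ring carbon.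

Step 7
Reactants: 5 5-iodo-2,2-dimethyl-4H-benzo[d][1,3]dioxine; 8 triethyl({2-[(2S)-oxiran-2-yl]propan-2-yl}oxy)silane; 11 (4S,5S)-4,5-diethenyl-2,2-dimethyl-1,3-dioxolane
Product: 12 (2S)-1-{5-[(E)-2-[(4S,5S)-5-ethenyl-2,2-dimethyl-1,3-dioxolan-4-yl]ethenyl]-2,2-dimethyl-4H-benzo[d][1,3]dioxin-6-yl}-3-methyl-3-[(triethylsilyl)oxy]butan-2-ol
Conditions: Pd(OAc)2 (10 mol %), XPhos (20 mol %), potassium 5-norbornene-2-carboxylate (1.5 equiv), 8 (2 equiv), 11 (3 equiv), NMP, 70 °C, argon
Reagents that add atoms: none
Why: Catellani reaction (palladium/norbornene cooperative catalysis) in its known variant with a terminal epoxide as ortho-alkylating agent and a Heck termination. Zerovalent palladium inserts into the C–I bond of 5, the aryl–palladium species adds syn and exo across the norbornene carboxylate, and carboxylate-assisted palladation of the only free ortho C–H (C6–H of 5, C4 of the target) gives a five-membered aryl–norbornyl palladacycle of divalent palladium. This electron-rich palladacycle opens 8 in an SN2 manner at its unsubstituted CH2 terminus, helped by the potassium carboxylate held on the norbornene, and reductive elimination from the resulting tetravalent palladium alkyl forms the C4–C1'' bond. With both ortho positions filled, steric pressure drives β-carbon elimination of the norbornene, and the released 2,6-disubstituted aryl–palladium species inserts a vinyl group of 11 at its terminal carbon and loses the benzylic hydrogen by syn β-hydride elimination to give the conjugated E-styrene, which forms the C3–C1' bond. No ring is closed and no stereocentre is created: the C–O bond at the stereocentre of 8 is never broken, so S is retained at C2'', and the two dioxolane centres of 11 are spectators. Site selectivity on ring A is secured by the CH2O substituent at C4a of 5, which leaves one ortho C–H only, excludes double alkylation and enforces norbornene extrusion, while the ring strain of norbornene makes it insert before 11 does. The two vinyl groups of 11 are homotopic through its C2 axis, so only mono- against double arylation has to be controlled, which the excess of 11 does. Closure of the new hydroxyl onto palladium by C–O reductive elimination is held back by the carboxylic acid buffer, which keeps it protonated, and by the bulk of the neighbouring C(CH3)2OSiEt3 group.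

Step 8
Reactants: 12 (2S)-1-{5-[(E)-2-[(4S,5S)-5-ethenyl-2,2-dimethyl-1,3-dioxolan-4-yl]ethenyl]-2,2-dimethyl-4H-benzo[d][1,3]dioxin-6-yl}-3-methyl-3-[(triethylsilyl)oxy]butan-2-ol; 13 hept-1-ene
Product: 14 (2S)-1-{5-[(E)-2-{(4S,5S)-5-[(E)-hept-1-en-1-yl]-2,2-dimethyl-1,3-dioxolan-4-yl}ethenyl]-2,2-dimethyl-4H-benzo[d][1,3]dioxin-6-yl}-3-methyl-3-[(triethylsilyl)oxy]butan-2-ol
Conditions: 13 (5 equiv), second-generation Grubbs catalyst RuCl2(=CHPh)(H2IMes)(PCy3) (5 mol %), CH2Cl2, 40 °C
Reagents that add atoms: none
Why: Olefin cross metathesis between a slowly homodimerising allylic-oxygenated vinyl group and an excess of a simple terminal alkene, a pairing that should favour the cross product and, under thermodynamic control, the E alkene. The styrene C1'=C2' is 1,2-disubstituted and shielded by two ortho substituents and the dioxolane, ring closure of the 1,5-diene would give a cyclobutene and is excluded, and the free secondary alcohol is tolerated.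

Step 9
Reactants: 14 (2S)-1-{5-[(E)-2-{(4S,5S)-5-[(E)-hept-1-en-1-yl]-2,2-dimethyl-1,3-dioxolan-4-yl}ethenyl]-2,2-dimethyl-4H-benzo[d][1,3]dioxin-6-yl}-3-methyl-3-[(triethylsilyl)oxy]butan-2-ol
Product: 15 4-[(2S)-2,3-dihydroxy-3-methylbutyl]-3-[(1E,3S,4S,5E)-3,4-dihydroxyundeca-1,5-dien-1-yl]-2-(hydroxymethyl)phenol
Conditions: 1 M aq HCl–THF (1:3), 0 °C to rt
Reagents that add atoms: none
Why: Specific-acid hydrolysis of two acetone ketals and one triethylsilyl ether in one operation; cleavage runs through the O–C(CH3)2 and O–Si bonds, so no C–O bond at a stereocentre is broken. Ketal hydrolysis should be much faster than ionisation of the C3' alcohol, whose cation is destabilised by the oxygen on C4', so short exposure at low temperature should spare the allylic diol and the salicyl alcohol.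

## Compound list

1 | 2-bromo-6-hydroxybenzaldehyde | O=Cc1c(O)cccc1Br | starting material
2 | 3-bromo-2-(hydroxymethyl)phenol | OCc1c(O)cccc1Br | intermediate
3 | 5-bromo-2,2-dimethyl-4H-benzo[d][1,3]dioxine | CC1(C)OCc2c(Br)cccc2O1 | intermediate
4 | (2,2-dimethyl-4H-benzo[d][1,3]dioxin-5-yl)lithium | [Li]c1cccc2OC(C)(C)OCc12 | intermediate
5 | 5-iodo-2,2-dimethyl-4H-benzo[d][1,3]dioxine | CC1(C)OCc2c(I)cccc2O1 | intermediate
6 | methyl (2S)-oxirane-2-carboxylate (methyl (S)-glycidate) | COC(=O)[C@@H]1CO1 | starting material
7 | 2-[(2S)-oxiran-2-yl]propan-2-ol | CC(C)(O)[C@@H]1CO1 | intermediate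
8 | triethyl({2-[(2S)-oxiran-2-yl]propan-2-yl}oxy)silane | CC[Si](CC)(CC)OC(C)(C)[C@@H]1CO1 | intermediate
9 | dimethyl (4R,5R)-2,2-dimethyl-1,3-dioxolane-4,5-dicarboxylate | COC(=O)[C@@H]1OC(C)(C)O[C@H]1C(=O)OC | starting material
10 | (4R,5R)-2,2-dimethyl-1,3-dioxolane-4,5-dicarbaldehyde | O=C[C@@H]1OC(C)(C)O[C@H]1C=O | intermediate
11 | (4S,5S)-4,5-diethenyl-2,2-dimethyl-1,3-dioxolane | C=C[C@@H]1OC(C)(C)O[C@H]1C=C | intermediate
12 | (2S)-1-{5-[(E)-2-[(4S,5S)-5-ethenyl-2,2-dimethyl-1,3-dioxolan-4-yl]ethenyl]-2,2-dimethyl-4H-benzo[d][1,3]dioxin-6-yl}-3-methyl-3-[(triethylsilyl)oxy]butan-2-ol | CC1(C)OCc2c(/C=C/[C@@H]3OC(C)(C)O[C@H]3C=C)c(C[C@H](O)C(C)(C)O[Si](CC)(CC)CC)ccc2O1 | intermediate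
13 | hept-1-ene | C=CCCCCC | starting material
14 | (2S)-1-{5-[(E)-2-{(4S,5S)-5-[(E)-hept-1-en-1-yl]-2,2-dimethyl-1,3-dioxolan-4-yl}ethenyl]-2,2-dimethyl-4H-benzo[d][1,3]dioxin-6-yl}-3-methyl-3-[(triethylsilyl)oxy]butan-2-ol | CCCCC/C=C/[C@@H]1OC(C)(C)O[C@H]1/C=C/c1c(C[C@H](O)C(C)(C)O[Si](CC)(CC)CC)ccc2OC(C)(C)OCc12 | intermediate
15 | 4-[(2S)-2,3-dihydroxy-3-methylbutyl]-3-[(1E,3S,4S,5E)-3,4-dihydroxyundeca-1,5-dien-1-yl]-2-(hydroxymethyl)phenol | CCCCC/C=C/[C@H](O)[C@@H](O)/C=C/c1c(C[C@H](O)C(C)(C)O)ccc(O)c1CO | target

## Step count and least certain steps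

Total number of steps: 9. Longest linear sequence: 6 steps (steps 1, 2, 3, 7, 8, 9).

**Step 7 (key step).** Three things are most likely to go wrong.
- Epoxide 8 is branched next to its stereocentre. Its opening by the palladacycle may be slower than premature reductive elimination of the palladacycle onto the norbornyl carbon, or slower than direct vinylation without alkylation.
- The terminating alkene is electron-neutral and the aryl–palladium species is hindered. Insertion may therefore lose against ring closure through the new hydroxyl group, or against loss of palladium by protonation.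
- β-Hydride elimination towards the dioxolane C–H, or migration of the remaining vinyl group by palladium hydride, would erode the product.

A shift of the silyl group from the tertiary to the secondary oxygen is harmless, because both isomers converge at 15.

The fallback builds the two bonds separately with known chemistry. It sets out from 3, 8 and 11 and returns at 12. Iodination of 3 para to the ring oxygen (NIS, cat. CF3CO2H, MeCN) should give 5-bromo-6-iodo-2,2-dimethyl-4H-benzo[d][1,3]dioxine F1. Selective iodine–magnesium exchange (i-PrMgCl·LiCl, THF, −40 °C) and CuI-catalysed opening of 8 at its CH2 end should give (2S)-1-(5-bromo-2,2-dimethyl-4H-benzo[d][1,3]dioxin-6-yl)-3-methyl-3-[(triethylsilyl)oxy]butan-2-ol F2. Cross metathesis of an excess of 11 with pinacol vinylboronate should give 2-[(E)-2-[(4S,5S)-5-ethenyl-2,2-dimethyl-1,3-dioxolan-4-yl]ethenyl]-4,4,5,5-tetramethyl-1,3,2-dioxaborolane F3. Suzuki–Miyaura coupling of F2 with F3 (Pd(OAc)2, SPhos, K3PO4, THF–H2O) then leads to 12 without a Heck insertion.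

**Step 9.** The internal trans-ketal of the chain is the slowest group to hydrolyse. If it needs longer or stronger acid, the cinnamyl-type C3' alcohol may ionise. That would lead to allylic transposition, loss of configuration, or capture at C1' by the C2'' hydroxyl, and the salicyl alcohol may also suffer.

The fallback removes the slow group from the plan. It sets out from 11 and returns at 15. Hydrolysis of 11 at the fragment stage (1 M aq HCl, THF), where nothing can ionise, gives (3S,4S)-hexa-1,5-diene-3,4-diol F4. Silylation (Et3SiCl, imidazole, DMF) gives (3S,4S)-3,4-bis[(triethylsilyl)oxy]hexa-1,5-diene F5. The reaction of step 7 with 5, 8 and F5 gives (2S)-1-{5-[(1E,3S,4S)-3,4-bis[(triethylsilyl)oxy]hexa-1,5-dien-1-yl]-2,2-dimethyl-4H-benzo[d][1,3]dioxin-6-yl}-3-methyl-3-[(triethylsilyl)oxy]butan-2-ol F6. Cross metathesis with 13 gives (2S)-1-{5-[(1E,3S,4S,5E)-3,4-bis[(triethylsilyl)oxy]undeca-1,5-dien-1-yl]-2,2-dimethyl-4H-benzo[d][1,3]dioxin-6-yl}-3-methyl-3-[(triethylsilyl)oxy]butan-2-ol F7. In F7 every group (three triethylsilyl ethers and the aryl alkyl ketal) should fall to pyridinium p-toluenesulfonate in MeOH to give 15.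

**Step 8.** The vinyl group sits on a branched, oxygenated carbon, so conversion may stall. E/Z selectivity may be incomplete, and separation is hard on a large, polar substrate. Ruthenium hydride may also move the double bond.

The fallback moves the metathesis to the fragment stage. It sets out from 11 and 13 and returns at 14. Cross metathesis of an excess of 11 with 13 gives (4S,5S)-4-ethenyl-5-[(E)-hept-1-en-1-yl]-2,2-dimethyl-1,3-dioxolane F8. F8 can be freed from the Z isomer on AgNO3-impregnated silica, and unreacted 11 is recycled. F8 then takes the place of 11 in the reaction of step 7 with 5 and 8, where only its monosubstituted alkene should insert, and 14 is formed directly.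

**Step 6.** Over-reduction of one ester to the alcohol, incomplete collapse of the aluminium hemiacetals before the ylide is spent, and loss of the volatile product on concentration are the likely failures.

The fallback separates the redox events. It sets out from 9 and returns at 10 and 11. Full reduction (LiAlH4, THF) gives [(4S,5S)-2,2-dimethyl-1,3-dioxolane-4,5-diyl]dimethanol F9. Double Swern oxidation gives 10, which is used crude in the Wittig methylenation to 11.

**Step 4.** The epoxide may be opened by halide or by the Grignard reagent, the magnesium alkoxide may trigger Payne-type migration on warming, and the small water-soluble alcohol may be lost on work-up.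

The fallback postpones the methyl addition until the epoxide is gone. It sets out from 6 (with 5 and 11) and returns at 15. Compound 6 itself serves as the epoxide in the reaction of step 7 and gives methyl (2S)-3-{5-[(E)-2-[(4S,5S)-5-ethenyl-2,2-dimethyl-1,3-dioxolan-4-yl]ethenyl]-2,2-dimethyl-4H-benzo[d][1,3]dioxin-6-yl}-2-hydroxypropanoate F10. MeMgCl (4 equiv, THF, 0 °C) gives (2S)-1-{5-[(E)-2-[(4S,5S)-5-ethenyl-2,2-dimethyl-1,3-dioxolan-4-yl]ethenyl]-2,2-dimethyl-4H-benzo[d][1,3]dioxin-6-yl}-3-methylbutane-2,3-diol F11. Cross metathesis with 13 gives (2S)-1-{5-[(E)-2-{(4S,5S)-5-[(E)-hept-1-en-1-yl]-2,2-dimethyl-1,3-dioxolan-4-yl}ethenyl]-2,2-dimethyl-4H-benzo[d][1,3]dioxin-6-yl}-3-methylbutane-2,3-diol F12. The conditions of step 9 convert F12 into 15.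

## Further compounds

F1 | step 7 | 5-bromo-6-iodo-2,2-dimethyl-4H-benzo[d][1,3]dioxine | CC1(C)OCc2c(Br)c(I)ccc2O1
F2 | step 7 | (2S)-1-(5-bromo-2,2-dimethyl-4H-benzo[d][1,3]dioxin-6-yl)-3-methyl-3-[(triethylsilyl)oxy]butan-2-ol | CC[Si](CC)(CC)OC(C)(C)[C@@H](O)Cc1ccc2OC(C)(C)OCc2c1Br
F3 | step 7 | 2-[(E)-2-[(4S,5S)-5-ethenyl-2,2-dimethyl-1,3-dioxolan-4-yl]ethenyl]-4,4,5,5-tetramethyl-1,3,2-dioxaborolane | C=C[C@@H]1OC(C)(C)O[C@H]1/C=C/B1OC(C)(C)C(C)(C)O1
F4 | step 9 | (3S,4S)-hexa-1,5-diene-3,4-diol | C=C[C@H](O)[C@@H](O)C=C
F5 | step 9 | (3S,4S)-3,4-bis[(triethylsilyl)oxy]hexa-1,5-diene | C=C[C@H](O[Si](CC)(CC)CC)[C@@H](O[Si](CC)(CC)CC)C=C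
F6 | step 9 | (2S)-1-{5-[(1E,3S,4S)-3,4-bis[(triethylsilyl)oxy]hexa-1,5-dien-1-yl]-2,2-dimethyl-4H-benzo[d][1,3]dioxin-6-yl}-3-methyl-3-[(triethylsilyl)oxy]butan-2-ol | C=C[C@H](O[Si](CC)(CC)CC)[C@@H](O[Si](CC)(CC)CC)/C=C/c1c(C[C@H](O)C(C)(C)O[Si](CC)(CC)CC)ccc2OC(C)(C)OCc12
F7 | step 9 | (2S)-1-{5-[(1E,3S,4S,5E)-3,4-bis[(triethylsilyl)oxy]undeca-1,5-dien-1-yl]-2,2-dimethyl-4H-benzo[d][1,3]dioxin-6-yl}-3-methyl-3-[(triethylsilyl)oxy]butan-2-ol | CCCCC/C=C/[C@H](O[Si](CC)(CC)CC)[C@@H](O[Si](CC)(CC)CC)/C=C/c1c(C[C@H](O)C(C)(C)O[Si](CC)(CC)CC)ccc2OC(C)(C)OCc12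
F8 | step 8 | (4S,5S)-4-ethenyl-5-[(E)-hept-1-en-1-yl]-2,2-dimethyl-1,3-dioxolane | CCCCC/C=C/[C@@H]1OC(C)(C)O[C@H]1C=C
F9 | step 6 | [(4S,5S)-2,2-dimethyl-1,3-dioxolane-4,5-diyl]dimethanol | OC[C@@H]1OC(C)(C)O[C@H]1CO
F10 | step 4 | methyl (2S)-3-{5-[(E)-2-[(4S,5S)-5-ethenyl-2,2-dimethyl-1,3-dioxolan-4-yl]ethenyl]-2,2-dimethyl-4H-benzo[d][1,3]dioxin-6-yl}-2-hydroxypropanoate | COC(=O)[C@@H](O)Cc1ccc2OC(C)(C)OCc2c1/C=C/[C@@H]1OC(C)(C)O[C@H]1C=C
F11 | step 4 | (2S)-1-{5-[(E)-2-[(4S,5S)-5-ethenyl-2,2-dimethyl-1,3-dioxolan-4-yl]ethenyl]-2,2-dimethyl-4H-benzo[d][1,3]dioxin-6-yl}-3-methylbutane-2,3-diol | CC(C)(O)[C@@H](O)Cc1ccc2OC(C)(C)OCc2c1/C=C/[C@@H]1OC(C)(C)O[C@H]1C=C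
F12 | step 4 | (2S)-1-{5-[(E)-2-{(4S,5S)-5-[(E)-hept-1-en-1-yl]-2,2-dimethyl-1,3-dioxolan-4-yl}ethenyl]-2,2-dimethyl-4H-benzo[d][1,3]dioxin-6-yl}-3-methylbutane-2,3-diol | CCCCC/C=C/[C@@H]1OC(C)(C)O[C@H]1/C=C/c1c(C[C@H](O)C(C)(C)O)ccc2OC(C)(C)OCc12
A1 | alternative 1 | 5-[(E)-2-[(4S,5S)-5-ethenyl-2,2-dimethyl-1,3-dioxolan-4-yl]ethenyl]-2,2-dimethyl-4H-benzo[d][1,3]dioxine | C=C[C@@H]1OC(C)(C)O[C@H]1/C=C/c1cccc2OC(C)(C)OCc12
A2 | alternative 1 | 6-bromo-5-[(E)-2-[(4S,5S)-5-ethenyl-2,2-dimethyl-1,3-dioxolan-4-yl]ethenyl]-2,2-dimethyl-4H-benzo[d][1,3]dioxine | C=C[C@@H]1OC(C)(C)O[C@H]1/C=C/c1c(Br)ccc2OC(C)(C)OCc12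
A3 | alternative 1 | 5-[(E)-2-[(4S,5S)-5-ethenyl-2,2-dimethyl-1,3-dioxolan-4-yl]ethenyl]-2,2-dimethyl-6-(3-methylbut-2-en-1-yl)-4H-benzo[d][1,3]dioxine | C=C[C@@H]1OC(C)(C)O[C@H]1/C=C/c1c(CC=C(C)C)ccc2OC(C)(C)OCc12
A4 | alternative 2 | 3-(methoxymethoxy)-6-{[(4S)-2,2,5,5-tetramethyl-1,3-dioxolan-4-yl]methyl}-2-(trimethylsilyl)phenyl trifluoromethanesulfonate | COCOc1ccc(C[C@@H]2OC(C)(C)OC2(C)C)c(OS(=O)(=O)C(F)(F)F)c1[Si](C)(C)C
A5 | alternative 2 | (4S,5S)-4-[(E)-hept-1-en-1-yl]-5-[(E)-2-iodoethenyl]-2,2-dimethyl-1,3-dioxolane | CCCCC/C=C/[C@@H]1OC(C)(C)O[C@H]1/C=C/I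
A6 | alternative 2 | 6-[(E)-2-{(4S,5S)-5-[(E)-hept-1-en-1-yl]-2,2-dimethyl-1,3-dioxolan-4-yl}ethenyl]-2-(methoxymethoxy)-5-{[(4S)-2,2,5,5-tetramethyl-1,3-dioxolan-4-yl]methyl}benzaldehyde | CCCCC/C=C/[C@@H]1OC(C)(C)O[C@H]1/C=C/c1c(C[C@@H]2OC(C)(C)OC2(C)C)ccc(OCOC)c1C=O
A7 | alternative 3 | 2,2-dimethyl-6-(3-methylbut-2-en-1-yl)-5-[(1E,3E,5E)-undeca-1,3,5-trien-1-yl]-4H-benzo[d][1,3]dioxine | CCCCC/C=C/C=C/C=C/c1c(CC=C(C)C)ccc2OC(C)(C)OCc12
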